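**Retrosynthetic overview**

1. The target is a (2S)-flavanone. Rings A and B are bought as arenes; ring C (the pyranone) is the only ring made, and it is closed at the O1–C8a bond.
2. The ring closure is an intramolecular addition–elimination (SNAr) run in the same flask as the crossed Claisen condensation that forms C2–C3: a formal [4+2] of a 2-fluoroaryl methyl ketone (C3–C4–C4a–C8a) with an ester C=O (C2=O1).
3. Enabling feature: C8a of ring A is ortho to the C4 carbonyl, so C8a–F/C4a/C4=O is a vinylogous acyl fluoride, and the enolate oxygen on C2 lies six atoms away (O1–C2=C3–C4–C4a–C8a), so only ring C can close.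
4. The ring is closed at the flavone level (C2 still sp2) because a C2-stereogenic flavanone ring-opens by retro-oxa-Michael under base. C2 is then set by Ru–NHC asymmetric hydrogenation to the (2S,4S)-flavan-4-ol, C4 is re-oxidised, and the benzyl ether is removed.
5. Order of ring formation: A and B (purchased), then C (step 3).

Key step: step 3

Assumption: in step 4 the antipode of the chiral NHC ligand is the one that delivers hydrogen to the C2 face giving 2S; (R,R)-SINpEt is written, and its mirror image is taken if the facial sense proves opposite.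

**Route**

Step 1
Reactants: 1 1-fluoro-2,3-dimethoxybenzene
Product: 4 1-(2-fluoro-3,4-dimethoxyphenyl)ethan-1-one, via aryllithium 2 (not isolated), via lithium hemiaminal adduct 3 (not isolated)
Conditions: n-BuLi, PMDTA, THF, −78 °C; then MeC(O)N(OMe)Me, −78 → 0 °C; aq. HCl
Reagents that add atoms: N-methoxy-N-methylacetamide, CC(=O)N(C)OC
Why: Fluorine-directed ortho-lithiation removes the only C–H ortho to fluorine (the most acidic ring position), and the aryllithium acylates the Weinreb amide once because the chelated tetrahedral adduct survives until acidic work-up (Weinreb ketone synthesis); no stereocentre is formed.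

Step 2
Reactants: 5 methyl 3-hydroxy-4,5-dimethoxybenzoate
Product: 6 methyl 3-(benzyloxy)-4,5-dimethoxybenzoate
Conditions: BnBr, K2CO3, DMF, 60 °C
Reagents that add atoms: benzyl bromide, BrCc1ccccc1
Why: Williamson etherification (SN2 of the phenoxide on benzyl bromide) masks the only acidic OH so that it can neither quench the enolate nor compete as a nucleophile in step 3; no stereocentre is involved.

Step 3
Reactants: 4 1-(2-fluoro-3,4-dimethoxyphenyl)ethan-1-one; 6 methyl 3-(benzyloxy)-4,5-dimethoxybenzoate
Product: 9 2-[3-(benzyloxy)-4,5-dimethoxyphenyl]-7,8-dimethoxy-4H-chromen-4-one, via sodium enolate 7 (not isolated), via sodium diketonate 8 (not isolated)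
Conditions: NaHMDS (2.2 equiv), THF, −78 → 50 °C; then DMF, 100 °C (THF distilled off); aq. work-up
Reagents that add atoms: none
Why: The sodium enolate 7 of ketone 4 attacks the ester carbonyl of 6 (crossed Claisen condensation, methoxide lost) to form C2–C3 and the chelated diketonate 8; in DMF the enolate oxygen on C2 adds to C8a, which is ortho to the C4 carbonyl and carries fluoride, giving a Meisenheimer-type adduct with the charge on the C4 oxygen, and loss of fluoride restores the aromatic A ring (addition–elimination SNAr). The closest known reaction type is the base-mediated intramolecular O-arylation of 1-(2-haloaryl)-1,3-diketones to chromones and flavones, here telescoped with the Claisen acylation that makes the diketone. Ring C closes through the six-membered array O1–C2=C3–C4–C4a–C8a, a 6-endo-trig oxa-Michael-type attack on the C8a=C4a–C4=O unit (6-exo-trig if counted on the C8a=C8 bond), allowed either way. No stereocentre is created: C2 is deliberately left sp2 so that no base-labile C2–O stereocentre next to an enolisable C3–H exists while base is present. The step needs O- over C-attack of the ambident diketonate and attack at C8a only: the carbon terminus and the C4 oxygen could only form four-membered rings, fluoride sits only at C8a, and the anionic diketonate resists intermolecular attack by the methoxide set free in the Claisen stage.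

Step 4
Reactants: 9 2-[3-(benzyloxy)-4,5-dimethoxyphenyl]-7,8-dimethoxy-4H-chromen-4-one
Product: 10 (2S,4S)-2-[3-(benzyloxy)-4,5-dimethoxyphenyl]-7,8-dimethoxy-3,4-dihydro-2H-chromen-4-ol
Conditions: [Ru(cod)(2-methylallyl)2] (5 mol%), (R,R)-SINpEt·HBF4 (10 mol%), KOt-Bu (15 mol%), H2 (100 bar), toluene/n-hexane, 40 °C
Reagents that add atoms: none
Why: Ru–NHC-catalysed asymmetric hydrogenation of a flavone: the chiral ruthenium hydride adds H2 to one enantioface of the C2=C3 bond (catalyst control sets C2 as S) and then reduces the C4 carbonyl, expected mainly cis to the 2-aryl group (substrate control; C4 is sacrificial and any 4-epimer converges in step 5), while the aryl ethers and the benzyl group should stay intact under this homogeneous catalyst.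

Step 5
Reactants: 10 (2S,4S)-2-[3-(benzyloxy)-4,5-dimethoxyphenyl]-7,8-dimethoxy-3,4-dihydro-2H-chromen-4-ol
Product: 11 (2S)-2-[3-(benzyloxy)-4,5-dimethoxyphenyl]-7,8-dimethoxy-2,3-dihydro-4H-chromen-4-one
Conditions: Dess–Martin periodinane (1.3 equiv), CH2Cl2, 0 °C → rt
Reagents that add atoms: none
Why: Dess–Martin oxidation of the benzylic secondary alcohol to the aryl ketone is base-free, so C3 is never enolised and the C2 stereocentre set in step 4 cannot racemise by retro-oxa-Michael ring opening; the C4 stereocentre is removed.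

Step 6
Reactants: 11 (2S)-2-[3-(benzyloxy)-4,5-dimethoxyphenyl]-7,8-dimethoxy-2,3-dihydro-4H-chromen-4-one
Product: 12 (2S)-2-(3-hydroxy-4,5-dimethoxyphenyl)-7,8-dimethoxy-2,3-dihydro-4H-chromen-4-one
Conditions: H2 (1 atm), 10% Pd/C, EtOAc, rt, stopped at full conversion
Reagents that add atoms: none
Why: Heterogeneous hydrogenolysis of the benzyl aryl ether should be faster than reduction of the aryl ketone or cleavage of the cyclic benzylic C2–O1 bond and is neutral, so the 2S centre is retained and the 3'-OH is released.

**Compound list**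

1 | 1-fluoro-2,3-dimethoxybenzene | COc1cccc(F)c1OC | starting material
2 | (2-fluoro-3,4-dimethoxyphenyl)lithium | [Li]c1ccc(OC)c(OC)c1F | intermediate
3 | lithium 1-(2-fluoro-3,4-dimethoxyphenyl)-1-[methoxy(methyl)amino]ethan-1-olate (racemic tetrahedral adduct) | CC(O[Li])(N(C)OC)c1ccc(OC)c(OC)c1F | intermediate
4 | 1-(2-fluoro-3,4-dimethoxyphenyl)ethan-1-one | CC(=O)c1ccc(OC)c(OC)c1F | intermediate
5 | methyl 3-hydroxy-4,5-dimethoxybenzoate | COC(=O)c1cc(O)c(OC)c(OC)c1 | starting material
6 | methyl 3-(benzyloxy)-4,5-dimethoxybenzoate | COC(=O)c1cc(OCc2ccccc2)c(OC)c(OC)c1 | intermediate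
7 | sodium 1-(2-fluoro-3,4-dimethoxyphenyl)ethen-1-olate | [Na+].[O-]C(=C)c1ccc(OC)c(OC)c1F | intermediate
8 | sodium 1-[3-(benzyloxy)-4,5-dimethoxyphenyl]-3-(2-fluoro-3,4-dimethoxyphenyl)-3-oxoprop-1-en-1-olate | [Na+].[O-]C(=CC(=O)c1ccc(OC)c(OC)c1F)c1cc(OCc2ccccc2)c(OC)c(OC)c1 | intermediate
9 | 2-[3-(benzyloxy)-4,5-dimethoxyphenyl]-7,8-dimethoxy-4H-chromen-4-one (achiral flavone) | COc1ccc2c(c1OC)oc(-c1cc(OCc3ccccc3)c(OC)c(OC)c1)cc2=O | intermediate
10 | (2S,4S)-2-[3-(benzyloxy)-4,5-dimethoxyphenyl]-7,8-dimethoxy-3,4-dihydro-2H-chromen-4-ol (2,4-cis) | COc1cc([C@@H]2C[C@H](O)c3ccc(OC)c(OC)c3O2)cc(OCc2ccccc2)c1OC | intermediate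
11 | (2S)-2-[3-(benzyloxy)-4,5-dimethoxyphenyl]-7,8-dimethoxy-2,3-dihydro-4H-chromen-4-one | COc1cc([C@@H]2CC(=O)c3ccc(OC)c(OC)c3O2)cc(OCc2ccccc2)c1OC | intermediate
12 | (2S)-2-(3-hydroxy-4,5-dimethoxyphenyl)-7,8-dimethoxy-2,3-dihydro-4H-chromen-4-one | COc1cc([C@@H]2CC(=O)c3ccc(OC)c(OC)c3O2)cc(O)c1OC | target

**Step count and risks**

Total step count: 6. Longest linear sequence: 5 (steps 1, 3, 4, 5, 6; equally 2, 3, 4, 5, 6).

Steps most likely to fail:

Step 4. Hydrogen delivery to the C2=C3 bond of this electron-rich 2-aryl pyranone may show insufficient facial selectivity, or the transient flavanone may partly racemise under the catalytic base before its carbonyl is reduced. The fallback sets out from 9 and comes back at 10. Compound 9 is hydrogenated with the same ruthenium precursor and an achiral N-heterocyclic carbene (ICy) to racemic cis-2-[3-(benzyloxy)-4,5-dimethoxyphenyl]-7,8-dimethoxy-3,4-dihydro-2H-chromen-4-ol F1. F1 is resolved by lipase-catalysed transesterification (Burkholderia cepacia lipase, vinyl acetate, MTBE). The (4R) enantiomer should be acetylated faster, as is usual for lipases with benzylic secondary alcohols, to give (2R,4R)-2-[3-(benzyloxy)-4,5-dimethoxyphenyl]-7,8-dimethoxy-3,4-dihydro-2H-chromen-4-yl acetate F2. The unreacted (2S,4S)-alcohol is 10 and re-enters at step 5.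

Step 3. The methoxide set free in the acylation stage may attack C8a–F or open the pyranone at C2 at 100 °C, or the chelated diketonate may fail to reach C8a, so that ring closure stalls. The fallback sets out from 4 and comes back at 9. The lithium enolate of 4 (LDA, THF, −78 °C) is added to commercial 3-(benzyloxy)-4,5-dimethoxybenzaldehyde F3, with a cold acidic quench, to give racemic 3-[3-(benzyloxy)-4,5-dimethoxyphenyl]-1-(2-fluoro-3,4-dimethoxyphenyl)-3-hydroxypropan-1-one F4. F4 is oxidised with Dess–Martin periodinane, in the absence of any alkoxide, to 1-[3-(benzyloxy)-4,5-dimethoxyphenyl]-3-(2-fluoro-3,4-dimethoxyphenyl)propane-1,3-dione F5. F5 is then closed at O1–C8a in a separate step (K2CO3, DMF, 100 °C) to give 9.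

Step 6. Over-reduction may compete with debenzylation, by hydrogenolysis of the cyclic benzylic C2–O1 bond or reduction of the C4 carbonyl. The fallback sets out from 11 and comes back at 12. The benzyl ether is cleaved non-reductively with BCl3 and pentamethylbenzene as cation scavenger (CH2Cl2, −78 °C), which should leave the methyl ethers, the ketone and the C2–O1 bond alone. No new intermediate is made on this way (F0).

**Further compounds**

F1 | step 4 | rac-(2S*,4S*)-2-[3-(benzyloxy)-4,5-dimethoxyphenyl]-7,8-dimethoxy-3,4-dihydro-2H-chromen-4-ol (racemic cis, both enantiomers written) | COc1cc([C@@H]2C[C@H](O)c3ccc(OC)c(OC)c3O2)cc(OCc2ccccc2)c1OC.COc1cc([C@H]2C[C@@H](O)c3ccc(OC)c(OC)c3O2)cc(OCc2ccccc2)c1OC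
F2 | step 4 | (2R,4R)-2-[3-(benzyloxy)-4,5-dimethoxyphenyl]-7,8-dimethoxy-3,4-dihydro-2H-chromen-4-yl acetate | COc1cc([C@H]2C[C@@H](OC(C)=O)c3ccc(OC)c(OC)c3O2)cc(OCc2ccccc2)c1OC
F3 | step 3 | 3-(benzyloxy)-4,5-dimethoxybenzaldehyde | O=Cc1cc(OCc2ccccc2)c(OC)c(OC)c1
F4 | step 3 | rac-3-[3-(benzyloxy)-4,5-dimethoxyphenyl]-1-(2-fluoro-3,4-dimethoxyphenyl)-3-hydroxypropan-1-one | OC(CC(=O)c1ccc(OC)c(OC)c1F)c1cc(OCc2ccccc2)c(OC)c(OC)c1
F5 | step 3 | 1-[3-(benzyloxy)-4,5-dimethoxyphenyl]-3-(2-fluoro-3,4-dimethoxyphenyl)propane-1,3-dione | O=C(CC(=O)c1ccc(OC)c(OC)c1F)c1cc(OCc2ccccc2)c(OC)c(OC)c1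
F0 | step 6 | none | none
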